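## The problem

The target is a C30 triterpenoid made of two trans-fused 2,2-dimethyloxepane–cyclohexene bicycles (squalene numbering: oxepane O/C2–C7 and cyclohexene C6–C11, mirrored in the C14–C23 half), joined by the C12–C13 ethano bridge between the tetrasubstituted alkene carbons C11 and C14. The carbon skeleton is C2-symmetric and only the oxidation level differs, a carbinol at C3 (R) against a ketone at C22. Each half carries a quaternary, methyl-bearing ring-fusion carbon (C6/C19, S) and an oxygenated ring-fusion methine (C7/C18, S) whose hydrogen is anti to the angular methyl. C6 and C19 lie across the four-carbon linker and cannot control one another, so absolute control is needed twice, whereas C7 can be relayed from the adjacent C6, and C3, which is 1,4 to C6 across a flexible seven-membered ring, is best set by a reagent. The tetrasubstituted C10=C11 and C14=C15 alkenes do not tolerate electrophilic oxidants (peracids, dioxiranes, halonium or selenium reagents) or strong protic acid, the tertiary C2–O ether is prone to ionisation, and C7 is epimerisable whenever C2 is a carbonyl. The feature that opens the structure is that each quaternary carbon is bonded directly to a linker-bearing alkene carbon (C6–C11, C19–C14) and that C11–C12–C13–C14 is the carbon chain of hexa-1,5-diyne. With the ring oxygen removed from an oxepane, C2–C7 is a six-membered carbocycle with C6 β to C2, the skeleton of 3-methylcyclohex-2-en-1-one, so both quaternary centres can come from a two-fold conjugate alkenylation.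

## Retrosynthesis

**C3–H (19 to 18).** The carbinol and the ketone are the only elements that break the symmetry, so the last disconnection is the C3–H bond, leading to the C2-symmetric 3,22-dione 18. The alternative, mono-oxidation of a stereodefined 3,22-diol, would require C3 and C22 to be set correctly earlier, where no reliable control element exists. A ketone flanked by the quaternary C2 and the C4 methylene is a good substrate for catalyst-controlled reduction. The forward step must reduce one of two equivalent carbonyls, which is statistical and is handled by recycling.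

**C2–CH3 (twice per ring) and C3–O (18 to 12).** The gem-dimethyl groups and the C3 oxygen are removed to give bis(lactone) 12, through diol 17, its silyl ether 16, lactol 15 and the α-oxygenated lactones 14 and 13. The neighbouring cut, the O–C2 ether bond (hydroxy-epoxide opening), would need an electrophilic epoxidation in the presence of the tetrasubstituted alkenes and would have to favour 7-endo over 6-exo closure. The C–C cut needs only an enolate oxidation, an organolithium addition and a Lewis-acid-mediated methylation, none of which touches the alkenes. C2 is not stereogenic, and the C3 configuration need not be controlled because it is erased in 18.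

**O–C7 and O–C18 (12 to 11).** Removing the ring oxygen is a Baeyer–Villiger retron and gives the trans-fused bis(octalone) 11. The cut is preferred because C7 already carries its substituents in 11 and migrates with retention, and because in 11 the C7 epimers can still be separated or equilibrated before the centre is locked. The forward reaction must insert oxygen on the C7 side and must not epoxidise C10=C11.

**C10=C11 and C14=C15 (11 to 10).** Ring-closing metathesis is the natural retron, because the methylidene on C11 is exactly what an internal alkenyl nucleophile leaves behind. This leads to the tetraene diketone 10, in which the cyclohexene ring is replaced by two simple appendages. The forward step must close a tetrasubstituted alkene next to a quaternary carbon, twice. It is placed before the oxygen insertion so that the homoallylic alkene, which could undergo carbonyl-ene cyclisation under Lewis acid, is already consumed.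

**C7–C8 and C17–C18 (10 to 8 and 2).** The side chain is attached by enolate alkylation with iodide 2 (from alcohol 1). The enolate must lie between the carbonyl and the quaternary carbon, a regiochemistry that deprotonation cannot give but conjugate addition does. The nucleophile is therefore the bis(enol silane) 8. The forward step must alkylate a hindered enolate with an unactivated iodide, anti to the larger C6 substituent.

**C6–C11 and C14–C19 (8 to 5 and 6; 5 to 3 and 4).** The key cut gives bis(alkenylalane) 5 and two molecules of enone 6; 5 comes from diyne 3 and two molecules of hydride 4. Neighbouring cuts at C6 (C6–CH3, C6–C5 or C6–C7) would leave the C6–C11 bond to be made inside a more elaborate fragment. This cut reduces the whole C20 core to an achiral C6 diyne and a commercial C7 enone. The forward reaction must transfer the alkenyl group, not isobutyl, with high enantioselectivity at both ends, and must hand on the enolate regiochemistry.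

## Roads not taken

Alternative 1: Double Birch reductive methylation of a bibenzyl. The cut is C6–CH3 and C19–CH3; the rings C6–C11 and C14–C19 come from the arene rings of the bis(amide) A1. Li in liquid NH3 reduces each benzamide at the ipso and para carbons and the amide enolates are methylated with MeI to give the bis(cyclohexadiene) A2.

- Merits: the C10=C11 and C14=C15 alkenes come from the arenes, so no metathesis to a tetrasubstituted alkene is needed. Auxiliary-controlled alkylation gives separable diastereomers. C7 and C18 arrive as masked ketones, so the C7–O centre could be set by ring-controlled carbonyl reduction. In these two respects this road is better than the chosen one.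
- Weak points: the only oxepane carbon delivered with the quaternary centre is C5, as a tertiary amide on a quaternary carbon, which is hard to cleave. C2–C4, the gem-dimethyl group and the C3 oxygen must then be added and a seven-membered tertiary ether closed. Both ortho positions of each benzamide are substituted, which makes the selectivity of the reductive alkylation less certain. A1 needs its own synthesis and two equivalents of auxiliary.
- Comparison: the chosen plan sets against it a catalytic asymmetric step from two commercial compounds, and an enone that brings all six carbons C2–C7, so that the oxepane needs only an oxygen insertion.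

Alternative 2: Two-directional epoxonium cascade. The cut is O–C2, C6–C11, C14–C19 and O–C23. TMSOTf with a hindered pyridine ionises the terminal epoxides of the tetraepoxide A3, the internal epoxide oxygens attack C2 and C23, the trisubstituted alkenes attack C6 and C19, and proton loss gives the diol A4.

- Merits: all four rings, four bonds and both carbinols form in one operation, and A4 is one oxidation from the target. If cascade and substrate both deliver, this road is clearly shorter than the chosen one.
- Weak points: A3 requires four of six chain alkenes to be epoxidised with the central two untouched and six centres controlled. The terminal (3R,22R) and internal (6S,7S,18S,19S) epoxides are not of the like sense that a single chiral dioxirane catalyst gives along a polyprenyl chain. Each end must combine a 7-endo oxacyclisation with a carbocyclisation and end by proton loss specifically from C11 (C14). The C10 cation is within reach of the other central alkene, so further cation–olefin cyclisation competes. Two such events in one molecule multiply the losses.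
- Comparison: the chosen plan is longer but forms each bond in a separately optimisable step and fixes C6 and C19 by catalyst control.

Alternative 3: Oxepane first, carbocycle closed onto the lactone carbonyl. The cut is C7=C8 and C17=C18. A Takai–Utimoto titanium alkylidene (TiCl4, TMEDA, Zn, catalytic PbCl2, CH3CHBr2) converts each terminal alkene and lactone carbonyl of the bis(lactone) A5 into a ring enol ether, giving the bis(enol ether) A6.

- Merits: the ring closure forms a trisubstituted enol ether and avoids metathesis to a tetrasubstituted alkene. C7–H is set afterwards by reduction of the enol ether anti to the angular methyl. That is more reliable than the enolate alkylation on which the chosen plan depends.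
- Weak points: A5 contains the quaternary C6/C19 α to a lactone carbonyl, a stereodefined (Z)-tetrasubstituted acyclic alkene and a lactone on the tertiary C2 oxygen, and none of these is addressed. The titanium reagent must act in excess on two carbonyls flanked by quaternary carbons.
- Comparison: the chosen plan has to set its weaker C7 control against a one-step catalytic solution to C6 and C19 from commercial materials.

Key step: step 3

Assumption: squalene numbering (C1–C24 chain carbons) is used for skeletal positions in all intermediates, and the conjugate-addition product is isolated as its O-silylated enol form 8, not as the free diketone, because protonation would discard the C7/C18 enolate regiochemistry that the next step needs.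

## Route

Step 1
Reactants: 1 3-methylbut-3-en-1-ol
Product: 2 4-iodo-2-methylbut-1-ene
Conditions: I2, PPh3, imidazole, CH2Cl2, 0 °C to rt
Reagents that add atoms: iodine, II
Why: Appel-type iodination; the alkoxyphosphonium ion of the primary alcohol is displaced by iodide (SN2), and the 1,1-disubstituted alkene is inert under these neutral conditions.

Step 2
Reactants: 3 hexa-1,5-diyne; 4 diisobutylaluminium hydride (2 equiv)
Product: 5 hexa-1,5-diene-2,5-diylbis(diisobutylalane)
Conditions: Ni(dppp)Cl2 (3 mol% per alkyne), THF, 0 to 22 °C
Reagents that add atoms: diisobutylaluminium hydride (the second molecule of 4), CC(C)C[AlH]CC(C)C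
Why: Nickel-catalysed hydroalumination of terminal alkynes with the bidentate phosphine complex places aluminium on the internal carbon (α-selectivity), here at C11 and C14. The two alkynes are insulated by two methylenes and react independently, so two molecules of 4 are consumed, one Al–H per C≡C bond. The THF solution of 5 is used directly in step 3.

Step 3
Reactants: 5 hexa-1,5-diene-2,5-diylbis(diisobutylalane); 6 3-methylcyclohex-2-en-1-one (2.5 equiv)
Product: 8 2,5-bis[(1R)-1-methyl-3-(triethylsilyloxy)cyclohex-2-en-1-yl]hexa-1,5-diene, via bis(diisobutylaluminium enolate) 7 (not isolated)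
Conditions: CuCl2·2H2O (5 mol%), chiral sulfonate-bearing NHC introduced as its preformed silver complex (from the imidazolinium sulfonate and Ag2O, 2.5 mol%), THF, −15 to 4 °C; then Et3SiOTf, −78 to 0 °C
Reagents that add atoms: triethylsilyl trifluoromethanesulfonate, CC[Si](CC)(CC)OS(=O)(=O)C(F)(F)F
Why: The alane reduces divalent copper to the active monovalent NHC–copper species, which takes an alkenyl group from aluminium, binds the enone C=C bond and delivers the alkenyl group to the β-carbon, releasing an aluminium enolate; the same sequence then occurs at the second Al–C bond. The closest known reaction type is the NHC–copper-catalysed enantioselective conjugate addition of alkenylaluminium reagents, made by nickel-catalysed hydroalumination, to β-substituted cyclic enones to give all-carbon quaternary centres; the two-fold use on a diyne-derived reagent applies it to a new molecule. The C6–C11 and C14–C19 bonds form and no ring closes. C6 and C19 are set by the chiral carbene ligand, whose enantiomer is chosen to give R at each new centre (S in the target after the change of substituent priorities). The two events are independent, so a wrong-sense addition mostly diverts material into the meso diastereomer and the C2-symmetric product should be enriched in enantiomeric purity (Horeau principle). The step needs 1,4- over 1,2-addition, alkenyl over isobutyl transfer and complete reaction at both ends; these are secured by the copper catalyst's preference for sp2-group transfer, the β-substituted enone and the excess of 6. Et3SiOTf then silylates the aluminium enolate on oxygen without equilibration and fixes the C2=C7 and C23=C18 enol regiochemistry.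

Step 4
Reactants: 8 2,5-bis[(1R)-1-methyl-3-(triethylsilyloxy)cyclohex-2-en-1-yl]hexa-1,5-diene; 2 4-iodo-2-methylbut-1-ene (3 equiv)
Product: 10 (2S,3R,2'S,3'R)-3,3'-(hexa-1,5-diene-2,5-diyl)bis[3-methyl-2-(3-methylbut-3-en-1-yl)cyclohexan-1-one], via dilithium bis(enolate) 9 (not isolated)
Conditions: MeLi (2.2 equiv), THF, 0 °C to rt; then HMPA, 2, −78 to 0 °C
Reagents that add atoms: none
Why: MeLi cleaves the O–Si bonds to regenerate the regiodefined lithium enolate, which is C-alkylated by the primary iodide (regiospecific enolate alkylation). The electrophile should enter C7 anti to the pseudoaxial, branched alkenyl group on C6, giving the 2,3-trans arrangement (C8 anti to C11, syn to the methyl) that later becomes the trans ring fusion. C7 stays enolisable, so minor epimers can be separated or equilibrated at 11.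

Step 5
Reactants: 10 (2S,3R,2'S,3'R)-3,3'-(hexa-1,5-diene-2,5-diyl)bis[3-methyl-2-(3-methylbut-3-en-1-yl)cyclohexan-1-one]
Product: 11 5,5'-(ethane-1,2-diyl)bis[(4aR,8aS)-4a,6-dimethyl-3,4,4a,7,8,8a-hexahydronaphthalen-1(2H)-one]
Conditions: second-generation Hoveyda–Grubbs catalyst with the N,N'-di(o-tolyl) carbene ligand (2 × 5 mol%), toluene (0.005 M), 80 °C, argon purge
Reagents that add atoms: none
Why: Double ring-closing metathesis joins the two 1,1-disubstituted alkenes of each half into the six-membered ring with the tetrasubstituted C10=C11 (C14=C15) bond and loss of ethene. The only other intramolecular pairing, C11 with C14, would give a cyclobutene and does not compete. The 2,3-trans appendages on C6 and C7 can both sit equatorial and so close to the trans-fused octalone.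

Step 6
Reactants: 11 5,5'-(ethane-1,2-diyl)bis[(4aR,8aS)-4a,6-dimethyl-3,4,4a,7,8,8a-hexahydronaphthalen-1(2H)-one]
Product: 12 6,6'-(ethane-1,2-diyl)bis[(5aS,9aS)-5a,7-dimethyl-4,5,5a,8,9,9a-hexahydro-1-benzoxepin-2(3H)-one]
Conditions: Me3SiOOSiMe3 (3 equiv), Me3SiOTf (20 mol%), 4 Å sieves, CH2Cl2, −78 to −30 °C
Reagents that add atoms: bis(trimethylsilyl) peroxide, C[Si](C)(C)OO[Si](C)(C)C
Why: Lewis-acid-catalysed Baeyer–Villiger oxidation; the silyl peroxide adds to the activated carbonyl and the more substituted C7 (C18) migrates with retention, so the ring-fusion configuration passes unchanged into the lactone. Unlike a peracid, this reagent does not epoxidise the tetrasubstituted alkenes.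

Step 7
Reactants: 12 6,6'-(ethane-1,2-diyl)bis[(5aS,9aS)-5a,7-dimethyl-4,5,5a,8,9,9a-hexahydro-1-benzoxepin-2(3H)-one]
Product: 13 6,6'-(ethane-1,2-diyl)bis[(5aS,9aS)-3-hydroxy-5a,7-dimethyl-4,5,5a,8,9,9a-hexahydro-1-benzoxepin-2(3H)-one] (mixture of C3/C22 epimers)
Conditions: KHMDS (2.6 equiv), THF, −78 °C; then 2-(phenylsulfonyl)-3-phenyloxaziridine, −78 °C; aq. NH4Cl
Reagents that add atoms: 2-(phenylsulfonyl)-3-phenyloxaziridine, O=S(=O)(c1ccccc1)N1OC1c1ccccc1
Why: Electrophilic hydroxylation of the potassium lactone enolates by the N-sulfonyloxaziridine (Davis oxidation); at −78 °C the reagent does not attack unactivated alkenes. The C3 configuration is not controlled and need not be, since it is erased in step 11.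

Step 8
Reactants: 13 6,6'-(ethane-1,2-diyl)bis[(5aS,9aS)-3-hydroxy-5a,7-dimethyl-4,5,5a,8,9,9a-hexahydro-1-benzoxepin-2(3H)-one]
Product: 14 the 3,3'-bis(triethylsilyl ether) of 13 (C3/C22 epimers)
Conditions: Et3SiCl, imidazole, DMF, 0 °C to rt
Reagents that add atoms: chlorotriethylsilane, CC[Si](Cl)(CC)CC
Why: Routine silylation of a secondary alcohol. It prevents the α-hydroxy methyl ketone that would otherwise form in step 9 from α-ketol isomerisation and keeps the hydroxyl from consuming the organometallic reagents.

Step 9
Reactants: 14 the 3,3'-bis(triethylsilyl ether) of 13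
Product: 15 6,6'-(ethane-1,2-diyl)bis[(5aS,9aS)-2,5a,7-trimethyl-3-(triethylsilyloxy)-2,3,4,5,5a,8,9,9a-octahydro-1-benzoxepin-2-ol] (lactol, in equilibrium with the open hydroxy ketone; epimers at C2 and C3)
Conditions: MeLi (2.4 equiv), THF, −78 °C; aq. NH4Cl at −78 °C
Reagents that add atoms: methyllithium, [Li]C
Why: 1,2-Addition of MeLi to a lactone at low temperature stops at the lithium hemiketal, which the α-silyloxy group stabilises against collapse (the reaction type used on aldonolactones). Protonation gives the methyl lactol.

Step 10
Reactants: 15 6,6'-(ethane-1,2-diyl)bis[(5aS,9aS)-2,5a,7-trimethyl-3-(triethylsilyloxy)-2,3,4,5,5a,8,9,9a-octahydro-1-benzoxepin-2-ol]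
Product: 17 6,6'-(ethane-1,2-diyl)bis[(5aS,9aS)-2,2,5a,7-tetramethyl-2,3,4,5,5a,8,9,9a-octahydro-1-benzoxepin-3-ol] (C3/C22 epimers), via its bis(triethylsilyl ether) 16 (not isolated)
Conditions: Me3Al (8 equiv), Me3SiOTf (2.5 equiv), CH2Cl2, −78 to −20 °C; aq. potassium sodium tartrate; crude 16, AcOH–THF–H2O (3:1:1), rt
Reagents that add atoms: trimethylaluminium, C[Al](C)C
Why: Me3SiOTf ionises the lactol to the cyclic 2-methyl oxocarbenium ion, which Me3Al methylates (Lewis-acid-mediated C-methylation of a hemiketal, as in ketoside to C-glycoside conversions). C2 becomes a gem-dimethyl carbon, so no stereochemical question arises. The triethylsilyl ethers are then hydrolysed by dilute acetic acid, which is mild enough to spare the tetrasubstituted alkenes and the tertiary ethers.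

Step 11
Reactants: 17 6,6'-(ethane-1,2-diyl)bis[(5aS,9aS)-2,2,5a,7-tetramethyl-2,3,4,5,5a,8,9,9a-octahydro-1-benzoxepin-3-ol]
Product: 18 6,6'-(ethane-1,2-diyl)bis[(5aS,9aS)-2,2,5a,7-tetramethyl-4,5,5a,8,9,9a-hexahydro-1-benzoxepin-3(2H)-one]
Conditions: Dess–Martin periodinane, NaHCO3, CH2Cl2, rt
Reagents that add atoms: none
Why: Dess–Martin oxidation of the secondary alcohols under buffered, non-acidic conditions leaves the alkenes and the tertiary ethers untouched. All C3/C22 epimers converge on one C2-symmetric dione.

Step 12
Reactants: 18 6,6'-(ethane-1,2-diyl)bis[(5aS,9aS)-2,2,5a,7-tetramethyl-4,5,5a,8,9,9a-hexahydro-1-benzoxepin-3(2H)-one]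
Product: 19 (5aS,9aS)-6-{2-[(3R,5aS,9aS)-3-hydroxy-2,2,5a,7-tetramethyl-2,3,4,5,5a,8,9,9a-octahydro-1-benzoxepin-6-yl]ethyl}-2,2,5a,7-tetramethyl-4,5,5a,8,9,9a-hexahydro-1-benzoxepin-3(2H)-one
Conditions: (S)-2-methyl-CBS-oxazaborolidine (0.3 equiv), BH3·SMe2 (0.4 equiv), THF, −30 °C; MeOH quench
Reagents that add atoms: none
Why: Corey–Bakshi–Shibata reduction, in which the catalyst distinguishes the quaternary C2 (large) from the C4 methylene (small) and the (S)-catalyst should deliver hydride to give the 3R carbinol. With limiting borane one of the two equivalent, remote carbonyls is reduced on average, and the tetrasubstituted alkenes are not hydroborated at this temperature. Recovered 18 and over-reduced diol (after re-oxidation as in step 11) are recycled.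

## Compound list

1 | 3-methylbut-3-en-1-ol | CC(=C)CCO | starting material
2 | 4-iodo-2-methylbut-1-ene | CC(=C)CCI | intermediate
3 | hexa-1,5-diyne | C#CCCC#C | starting material
4 | diisobutylaluminium hydride | CC(C)C[AlH]CC(C)C | starting material
5 | hexa-1,5-diene-2,5-diylbis(diisobutylalane) | C=C([Al](CC(C)C)CC(C)C)CCC(=C)[Al](CC(C)C)CC(C)C | intermediate
6 | 3-methylcyclohex-2-en-1-one | CC1=CC(=O)CCC1 | starting material
7 | 2,5-bis[(1R)-3-(diisobutylalumanyloxy)-1-methylcyclohex-2-en-1-yl]hexa-1,5-diene (not isolated) | C=C(CCC(=C)[C@]1(C)CCCC(O[Al](CC(C)C)CC(C)C)=C1)[C@]1(C)CCCC(O[Al](CC(C)C)CC(C)C)=C1 | intermediate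
8 | 2,5-bis[(1R)-1-methyl-3-(triethylsilyloxy)cyclohex-2-en-1-yl]hexa-1,5-diene | C=C(CCC(=C)[C@]1(C)CCCC(O[Si](CC)(CC)CC)=C1)[C@]1(C)CCCC(O[Si](CC)(CC)CC)=C1 | intermediate
9 | dilithium bis(enolate) of the (R,R)-diketone, 2,5-bis[(1R)-3-lithiooxy-1-methylcyclohex-2-en-1-yl]hexa-1,5-diene (not isolated) | C=C(CCC(=C)[C@]1(C)CCCC(O[Li])=C1)[C@]1(C)CCCC(O[Li])=C1 | intermediate
10 | (2S,3R,2'S,3'R)-3,3'-(hexa-1,5-diene-2,5-diyl)bis[3-methyl-2-(3-methylbut-3-en-1-yl)cyclohexan-1-one] | C=C(CCC(=C)[C@]1(C)CCCC(=O)[C@H]1CCC(C)=C)[C@]1(C)CCCC(=O)[C@H]1CCC(C)=C | intermediate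
11 | 5,5'-(ethane-1,2-diyl)bis[(4aR,8aS)-4a,6-dimethyl-3,4,4a,7,8,8a-hexahydronaphthalen-1(2H)-one] (trans-fused) | C(CC1=C(C)CC[C@@H]2C(=O)CCC[C@@]12C)C1=C(C)CC[C@@H]2C(=O)CCC[C@@]12C | intermediate
12 | 6,6'-(ethane-1,2-diyl)bis[(5aS,9aS)-5a,7-dimethyl-4,5,5a,8,9,9a-hexahydro-1-benzoxepin-2(3H)-one] | C(CC1=C(C)CC[C@@H]2OC(=O)CCC[C@@]12C)C1=C(C)CC[C@@H]2OC(=O)CCC[C@@]12C | intermediate
13 | 6,6'-(ethane-1,2-diyl)bis[(5aS,9aS)-3-hydroxy-5a,7-dimethyl-4,5,5a,8,9,9a-hexahydro-1-benzoxepin-2(3H)-one], C3/C22 configuration not controlled | C(CC1=C(C)CC[C@@H]2OC(=O)C(O)CC[C@@]12C)C1=C(C)CC[C@@H]2OC(=O)C(O)CC[C@@]12C | intermediate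
14 | 3,3'-bis(triethylsilyl ether) of 13, C3/C22 configuration not controlled | C(CC1=C(C)CC[C@@H]2OC(=O)C(O[Si](CC)(CC)CC)CC[C@@]12C)C1=C(C)CC[C@@H]2OC(=O)C(O[Si](CC)(CC)CC)CC[C@@]12C | intermediate
15 | 6,6'-(ethane-1,2-diyl)bis[(5aS,9aS)-2,5a,7-trimethyl-3-(triethylsilyloxy)-2,3,4,5,5a,8,9,9a-octahydro-1-benzoxepin-2-ol], C2 and C3 configuration not controlled | C(CC1=C(C)CC[C@@H]2OC(C)(O)C(O[Si](CC)(CC)CC)CC[C@@]12C)C1=C(C)CC[C@@H]2OC(C)(O)C(O[Si](CC)(CC)CC)CC[C@@]12C | intermediate
16 | 6,6'-(ethane-1,2-diyl)bis[(5aS,9aS)-2,2,5a,7-tetramethyl-3-(triethylsilyloxy)-2,3,4,5,5a,8,9,9a-octahydro-1-benzoxepine], C3 configuration not controlled (not isolated) | C(CC1=C(C)CC[C@@H]2OC(C)(C)C(O[Si](CC)(CC)CC)CC[C@@]12C)C1=C(C)CC[C@@H]2OC(C)(C)C(O[Si](CC)(CC)CC)CC[C@@]12C | intermediate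
17 | 6,6'-(ethane-1,2-diyl)bis[(5aS,9aS)-2,2,5a,7-tetramethyl-2,3,4,5,5a,8,9,9a-octahydro-1-benzoxepin-3-ol], C3/C22 configuration not controlled | C(CC1=C(C)CC[C@@H]2OC(C)(C)C(O)CC[C@@]12C)C1=C(C)CC[C@@H]2OC(C)(C)C(O)CC[C@@]12C | intermediate
18 | 6,6'-(ethane-1,2-diyl)bis[(5aS,9aS)-2,2,5a,7-tetramethyl-4,5,5a,8,9,9a-hexahydro-1-benzoxepin-3(2H)-one] | C(CC1=C(C)CC[C@@H]2OC(C)(C)C(=O)CC[C@@]12C)C1=C(C)CC[C@@H]2OC(C)(C)C(=O)CC[C@@]12C | intermediate
19 | (5aS,9aS)-6-{2-[(3R,5aS,9aS)-3-hydroxy-2,2,5a,7-tetramethyl-2,3,4,5,5a,8,9,9a-octahydro-1-benzoxepin-6-yl]ethyl}-2,2,5a,7-tetramethyl-4,5,5a,8,9,9a-hexahydro-1-benzoxepin-3(2H)-one, (3R,6S,7S,18S,19S) in squalene numbering | CC1=C(CCC2=C(C)CC[C@@H]3OC(C)(C)[C@H](O)CC[C@@]23C)[C@]2(C)CCC(=O)C(C)(C)O[C@H]2CC1 | target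

## Step count and least certain steps

Total: 12 steps. Longest linear sequence: 11 steps (steps 2–12, from hexa-1,5-diyne); step 1 is a one-step side branch.

**Step 3 (key step).** The second conjugate addition may be incomplete and leave a half-reacted, protonated alkenyl arm. Isobutyl transfer may compete. Any β-alkenyl isomer from the hydroalumination is carried through. Wrong-sense additions build up the meso diastereomer, which is hard to separate at this stage.
Fallback: run the sequence one alkyne at a time, setting out from 3, 4 and 6. Hydroalumination of excess 3 with one equivalent of 4 gives (hex-1-en-5-yn-2-yl)diisobutylalane F1. Copper-catalysed addition to one equivalent of 6 gives the aluminium enolate F2, which Et3SiOTf converts into the mono(enol silane) F3. A second nickel-catalysed hydroalumination of the remaining alkyne gives the alane F4, and a second conjugate addition to 6 gives the mixed aluminium enolate/enol silane F5, which is silylated to rejoin the route at 8. Each stage is then exactly the single-alkyne process and can be purified and analysed on its own.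

**Step 4.** Alkylation at the enolate carbon next to the quaternary centre may be slow. The iodide can be lost by elimination to isoprene, proton transfer can scramble the enolate or cause dialkylation, and facial selectivity at C7 may be modest.
Fallback: replace alkylation by conjugate addition, setting out from 8. A TiCl4-mediated Mukaiyama–Michael addition to but-3-en-2-one gives the bis(3-oxobutyl) tetraketone F6. Wittig methylenation (Ph3P=CH2, low temperature) of the unhindered methyl ketones, in preference to the ring carbonyls shielded by C7 and the axial C6 substituent, returns to 10. Incomplete C7 selectivity from either route can be corrected by base equilibration and separation of the ring-fusion epimers at 11.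

**Step 5.** The catalyst may decompose before the hindered tetrasubstituted alkenes close, only one ring may close, or ruthenium hydrides may isomerise the 1,1-disubstituted alkenes.
Fallback: close the rings by carbonyl coupling, setting out from 10. NaBH4 reduces the ring carbonyls to the diol F7. Ozonolysis (O3, then Me2S) of the four methylidene groups gives the tetraketone diol F8. Intramolecular McMurry coupling (TiCl3, Zn–Cu, DME, reflux) of each C10/C11 and C14/C15 ketone pair closes the tetrasubstituted cyclohexenes and gives the bis(octalinol) F9. Dess–Martin oxidation returns to 11.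

**Step 6.** Peroxide addition to the hindered carbonyl may be slow, so that Lewis-acid-induced alkene isomerisation or a transannular carbonyl-ene process competes; the wrong α-carbon may also migrate.
Fallback: accept epoxidation and undo it, setting out from 11. Excess mCPBA (NaHCO3, CH2Cl2) epoxidises both alkenes and then carries out the Baeyer–Villiger oxidation to give the bis(epoxy lactone) F10. Deoxygenation with Cp2TiCl (from Cp2TiCl2 and Zn; trivalent titanium opens the epoxide to a tertiary radical, which is reduced and eliminated) restores the alkenes and returns to 12.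

**Step 10 (with step 9).** The tetrahedral intermediate of step 9 may collapse and take up a second MeLi, or the α-silyloxy lactone may be enolised. In step 10 the open-chain hydroxy ketone may be methylated at carbonyl, giving an acyclic tertiary alcohol in place of the cyclic ether, or the oxocarbenium ion may eliminate to an enol ether.
Fallback: keep the ring closed throughout, setting out from 14. Petasis methylenation (Cp2TiMe2, toluene, 70 °C) gives the exocyclic enol ether F11. Acid-catalysed addition of MeOH (PPTS) gives the cyclic methyl ketal F12. Me3Al/Me3SiOTf then replaces methoxide by methyl and returns to 16, which is desilylated as in step 10.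

## Further compounds

F1 | step 3 | (hex-1-en-5-yn-2-yl)diisobutylalane | C=C(CCC#C)[Al](CC(C)C)CC(C)C
F2 | step 3 | diisobutylaluminium enolate of (3R)-3-(hex-1-en-5-yn-2-yl)-3-methylcyclohexan-1-one | C#CCCC(=C)[C@]1(C)CCCC(O[Al](CC(C)C)CC(C)C)=C1
F3 | step 3 | triethyl{[(3R)-3-(hex-1-en-5-yn-2-yl)-3-methylcyclohex-1-en-1-yl]oxy}silane | C#CCCC(=C)[C@]1(C)CCCC(O[Si](CC)(CC)CC)=C1
F4 | step 3 | diisobutyl{5-[(1R)-1-methyl-3-(triethylsilyloxy)cyclohex-2-en-1-yl]hexa-1,5-dien-2-yl}alane | C=C([Al](CC(C)C)CC(C)C)CCC(=C)[C@]1(C)CCCC(O[Si](CC)(CC)CC)=C1
F5 | step 3 | mixed diisobutylaluminium enolate / triethylsilyl enol ether of the (R,R)-diketone | C=C(CCC(=C)[C@]1(C)CCCC(O[Si](CC)(CC)CC)=C1)[C@]1(C)CCCC(O[Al](CC(C)C)CC(C)C)=C1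
F6 | step 4 | (2S,3R,2'S,3'R)-3,3'-(hexa-1,5-diene-2,5-diyl)bis[3-methyl-2-(3-oxobutyl)cyclohexan-1-one] | C=C(CCC(=C)[C@]1(C)CCCC(=O)[C@H]1CCC(C)=O)[C@]1(C)CCCC(=O)[C@H]1CCC(C)=O
F7 | step 5 | 3,3'-(hexa-1,5-diene-2,5-diyl)bis[(2S,3R)-3-methyl-2-(3-methylbut-3-en-1-yl)cyclohexan-1-ol], carbinol configuration not controlled | C=C(CCC(=C)[C@]1(C)CCCC(O)[C@H]1CCC(C)=C)[C@]1(C)CCCC(O)[C@H]1CCC(C)=C
F8 | step 5 | 1,4-bis[(1R,2S)-3-hydroxy-1-methyl-2-(3-oxobutyl)cyclohexyl]butane-1,4-dione, carbinol configuration not controlled | O=C(CCC(=O)[C@]1(C)CCCC(O)[C@H]1CCC(C)=O)[C@]1(C)CCCC(O)[C@H]1CCC(C)=O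
F9 | step 5 | 5,5'-(ethane-1,2-diyl)bis[(4aR,8aS)-4a,6-dimethyl-1,2,3,4,4a,7,8,8a-octahydronaphthalen-1-ol], carbinol configuration not controlled | C(CC1=C(C)CC[C@@H]2C(O)CCC[C@@]12C)C1=C(C)CC[C@@H]2C(O)CCC[C@@]12C
F10 | step 6 | bis(6,7-epoxide) of 12 (10,11;14,15-diepoxide in squalene numbering), epoxide configuration not controlled | C(CC13OC3(C)CC[C@@H]2OC(=O)CCC[C@@]12C)C13OC3(C)CC[C@@H]2OC(=O)CCC[C@@]12C
F11 | step 10 | 6,6'-(ethane-1,2-diyl)bis[(5aS,9aS)-5a,7-dimethyl-2-methylidene-3-(triethylsilyloxy)-2,3,4,5,5a,8,9,9a-octahydro-1-benzoxepine], C3 configuration not controlled | C(CC1=C(C)CC[C@@H]2OC(=C)C(O[Si](CC)(CC)CC)CC[C@@]12C)C1=C(C)CC[C@@H]2OC(=C)C(O[Si](CC)(CC)CC)CC[C@@]12C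
F12 | step 10 | 6,6'-(ethane-1,2-diyl)bis[(5aS,9aS)-2-methoxy-2,5a,7-trimethyl-3-(triethylsilyloxy)-2,3,4,5,5a,8,9,9a-octahydro-1-benzoxepine], C2 and C3 configuration not controlled | C(CC1=C(C)CC[C@@H]2OC(C)(OC)C(O[Si](CC)(CC)CC)CC[C@@]12C)C1=C(C)CC[C@@H]2OC(C)(OC)C(O[Si](CC)(CC)CC)CC[C@@]12C
A1 | alternative 1 | 2,2'-(ethane-1,2-diyl)bis(6-methoxy-3-methylbenzoic acid) bis-amide of 2-(methoxymethyl)pyrrolidine (enantiomer giving the drawn C6/C19 configuration of A2), auxiliary configuration not encoded in the SMILES of A1 and A2 | C(Cc1c(C)ccc(OC)c1C(=O)N1CCCC1COC)c1c(C)ccc(OC)c1C(=O)N1CCCC1COC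
A2 | alternative 1 | 6,6'-(ethane-1,2-diyl)bis(2-methoxy-1,5-dimethylcyclohexa-2,5-diene-1-carboxamide) of the same auxiliary | C(CC1=C(C)CC=C(OC)[C@@]1(C)C(=O)N2CCCC2COC)C1=C(C)CC=C(OC)[C@@]1(C)C(=O)N2CCCC2COC
A3 | alternative 2 | (3R,6S,7S,18S,19S,22R)-2,3;6,7;18,19;22,23-tetraepoxy-(10E,14E)-squalene | CC1(C)O[C@@H]1CC[C@]2(C)O[C@H]2CC/C(C)=C/CC/C=C(\C)CC[C@@H]3O[C@@]3(C)CC[C@H]4OC4(C)C
A4 | alternative 2 | C2-symmetric bis(oxepane–cyclohexene) (3R,22R)-3,22-diol | C(CC1=C(C)CC[C@@H]2OC(C)(C)[C@H](O)CC[C@@]12C)C1=C(C)CC[C@@H]2OC(C)(C)[C@H](O)CC[C@@]12C
A5 | alternative 3 | C2-symmetric bis(7,7-dimethyl-6-silyloxyoxepan-2-one) with a (Z)-tetrasubstituted 2-methylpenta-1,4-dienyl unit on each quaternary α-carbon | C(C/C(=C(\C)CC=C)[C@]1(C)CC[C@@H](O[Si](C)(C)C(C)(C)C)C(C)(C)OC1=O)/C(=C(\C)CC=C)[C@]1(C)CC[C@@H](O[Si](C)(C)C(C)(C)C)C(C)(C)OC1=O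
A6 | alternative 3 | C2-symmetric bis(bicyclic enol ether) with C7=C8 and C17=C18 | C(CC1=C(C)CC=C2OC(C)(C)[C@H](O[Si](C)(C)C(C)(C)C)CC[C@@]12C)C1=C(C)CC=C2OC(C)(C)[C@H](O[Si](C)(C)C(C)(C)C)CC[C@@]12C
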